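**Retrosynthetic overview**
- The coumarin is attached last: Mitsunobu etherification of the C11 alcohol with umbelliferone, then hydrolysis of the C3–O/C24–O acetonide.
- Ring B is formed second. The strategy rests on the unit C12H2=C8–C9(H)–C11H2–O in ring B: a carbon bearing CH2O next to a methylidene carbon is what a β‑titanoxy C9 radical (from a C9–C11 oxirane) leaves after 6‑exo‑dig addition to a C8≡C12 alkyne. Disconnecting C8–C9 gives a ring A epoxy alkyne.
- The oxirane comes from the C9 aldehyde and a sulfonium ylide; the acetonide from a triol made by hydride reduction of a β‑keto ester aldehyde; the C4 methyl from β‑keto ester alkylation.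
- Ring A is formed first, by a Diels–Alder reaction: the 2‑silyloxy diene of methyl 3‑oxopent‑4‑enoate (C1–C4, C24) plus (2E)‑2‑methylhept‑2‑en‑6‑ynal (C5, C10, C9, C10‑methyl, C6–C8, C12). The E geometry encodes the trans C5/C10 relationship; a chiral oxazaborolidinium catalyst sets the absolute configuration.
- Ring order: ring A (cycloaddition), ring B (radical closure), then the aryl ether.

Key step: step 11

Remark: drimane locants are used (C24 = the hydroxymethyl carbon on C4); the sense of induction in step 5 is assigned from the formyl C–H···O binding model of this catalyst class and is an assumption of the plan; the oxirane 16 is used as its mixture of C9 epimers.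

**Step 1**
Reactants: 1 methyl acetate; 2 acrolein
Product: 3 methyl 3-hydroxypent-4-enoate (racemic)
Conditions: LiN(i-Pr)2, THF, −78 °C; then 2; aq. NH4Cl
Reagents that add atoms: none
Why: Ester aldol addition; the lithium enolate of methyl acetate adds 1,2 to the enal at low temperature, and the carbinol centre is removed in step 2.

**Step 2**
Reactants: 3 methyl 3-hydroxypent-4-enoate
Product: 4 methyl 3-oxopent-4-enoate
Conditions: CrO3, H2SO4, acetone, 0 °C
Reagents that add atoms: none
Why: Jones oxidation of the allylic secondary alcohol is the standard access to this vinyl β‑keto ester (Nazarov reagent), and the acidic medium avoids base‑induced self‑Michael addition.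

**Step 3**
Reactants: 4 methyl 3-oxopent-4-enoate
Product: 5 methyl (2Z)-3-[(tert-butyldimethylsilyl)oxy]penta-2,4-dienoate
Conditions: LiN(SiMe3)2, THF, −78 °C; TBSOTf, −78 → 0 °C; non-aqueous work-up
Reagents that add atoms: tert-butyldimethylsilyl trifluoromethanesulfonate, CC(C)(C)[Si](C)(C)OS(=O)(=O)C(F)(F)F
Why: O‑Silylation of the lithium‑chelated β‑keto ester enolate should give the 2Z silyl dienol ether, in which the ester is trans to the vinyl group so that the diene can reach the s‑cis form.

**Step 4**
Reactants: 6 pent-4-yn-1-ol; 7 2-(triphenylphosphoranylidene)propanal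
Product: 9 (2E)-2-methylhept-2-en-6-ynal, via pent-4-ynal 8 (not isolated)
Conditions: TEMPO (cat.), PhI(OAc)2, CH2Cl2, rt; then 7, 40 °C
Reagents that add atoms: none
Why: Oxoammonium oxidation gives the volatile aldehyde, which is trapped in the same flask by Wittig olefination; the stabilised formyl ylide should give the E trisubstituted enal.

**Step 5**
Reactants: 5 methyl (2Z)-3-[(tert-butyldimethylsilyl)oxy]penta-2,4-dienoate; 9 (2E)-2-methylhept-2-en-6-ynal
Product: 11 methyl (2R,3R)-2-(but-3-yn-1-yl)-3-formyl-3-methyl-6-oxocyclohexane-1-carboxylate (C1 epimers plus enol), via silyl enol ether cycloadduct 10 (not isolated)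
Conditions: (S)-o-tolyl-CBS-oxazaborolidine (20 mol %), Tf2NH (18 mol %), CH2Cl2, −78 → −20 °C; then 1 M HCl, THF, 0 °C
Reagents that add atoms: none
Why: Catalytic enantioselective Diels–Alder reaction of a 2‑silyloxy diene with an α‑substituted enal bound to a chiral oxazaborolidinium ion: the silyloxy‑activated terminus C4 bonds to the enal β‑carbon C5 and C1 bonds to C10, suprafacial addition to the E alkene places the butynyl chain cis to the C10 methyl and trans to the formyl group, the catalyst shields one enal face (formyl C–H···O binding, diene approach anti to the phenyl group) and so fixes C5 and C10, the C4 centre stays epimerisable and does not matter, and dilute acid cleaves the silyl enol ether to the β‑keto ester.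

**Step 6**
Reactants: 11 methyl (2R,3R)-2-(but-3-yn-1-yl)-3-formyl-3-methyl-6-oxocyclohexane-1-carboxylate
Product: 12 methyl (1S,2S,3R)-2-(but-3-yn-1-yl)-3-formyl-1,3-dimethyl-6-oxocyclohexane-1-carboxylate
Conditions: MeI, K2CO3, acetone, rt
Reagents that add atoms: iodomethane, CI
Why: C‑Alkylation of a cyclic β‑keto ester enolate (only C4 is acidic toward K2CO3; the formyl group cannot enolise): iodomethane should enter anti to the vicinal C5 butynyl chain and the C10 methyl, which both lie on the lower face, as in the methylation of 4‑alkoxycarbonyl‑3‑oxodecalins anti to the angular methyl, so the new methyl is cis to C5–H and the ester becomes C24.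

**Step 7**
Reactants: 12 methyl (1S,2S,3R)-2-(but-3-yn-1-yl)-3-formyl-1,3-dimethyl-6-oxocyclohexane-1-carboxylate
Product: 13 (1R,2R,3S,4R)-3-(but-3-yn-1-yl)-2,4-bis(hydroxymethyl)-2,4-dimethylcyclohexan-1-ol
Conditions: LiAlH4, THF, −78 → 25 °C; Fieser work-up
Reagents that add atoms: none
Why: Hydride reduction of aldehyde, ketone and ester in one operation: at C3 the hydride should attack from the face of the C4 methyl and C5–H, anti to the C4 ester and the C5 chain (the usual outcome for 2‑alkyl‑2‑alkoxycarbonylcyclohexanones and 4,4‑disubstituted 3‑oxo terpenoids), which puts the C3 hydroxyl cis to C24H2OH; the isolated alkyne is inert.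

**Step 8**
Reactants: 13 (1R,2R,3S,4R)-3-(but-3-yn-1-yl)-2,4-bis(hydroxymethyl)-2,4-dimethylcyclohexan-1-ol
Product: 14 [(4aR,5S,6R,8aR)-5-(but-3-yn-1-yl)-2,2,4a,6-tetramethylhexahydro-4H-1,3-benzodioxin-6-yl]methanol
Conditions: 2,2-dimethoxypropane, PPTS (cat.), acetone, rt
Reagents that add atoms: 2,2-dimethoxypropane, COC(C)(C)OC
Why: Acid‑catalysed transketalisation: only the cis C3–OH/C24–OH pair can close a six‑membered acetonide, while the C9 hydroxyl on the opposite ring face stays free.

**Step 9**
Reactants: 14 [(4aR,5S,6R,8aR)-5-(but-3-yn-1-yl)-2,2,4a,6-tetramethylhexahydro-4H-1,3-benzodioxin-6-yl]methanol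
Product: 15 (4aR,5R,6R,8aR)-5-(but-3-yn-1-yl)-2,2,4a,6-tetramethylhexahydro-4H-1,3-benzodioxine-6-carbaldehyde
Conditions: Dess–Martin periodinane, NaHCO3, CH2Cl2, 0 °C → rt
Reagents that add atoms: none
Why: Dess–Martin oxidation of a neopentyl‑type primary alcohol to a non‑enolisable aldehyde; the buffer protects the acetonide.

**Step 10**
Reactants: 15 (4aR,5R,6R,8aR)-5-(but-3-yn-1-yl)-2,2,4a,6-tetramethylhexahydro-4H-1,3-benzodioxine-6-carbaldehyde
Product: 16 (4aR,5S,6R,8aR)-5-(but-3-yn-1-yl)-2,2,4a,6-tetramethyl-6-(oxiran-2-yl)hexahydro-4H-1,3-benzodioxine (both oxirane epimers)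
Conditions: Me3S+ I−, n-BuLi, THF, −10 °C → rt
Reagents that add atoms: trimethylsulfonium iodide, C[S+](C)C.[I-]
Why: Corey–Chaykovsky epoxidation: the small sulfonium methylide adds to the hindered, non‑enolisable aldehyde and closes the oxirane (C11 added); the ylide is too weak a base to remove the alkyne proton, and both C9 epimers are usable because C9 becomes planar in step 11.

**Step 11**
Reactants: 16 (4aR,5S,6R,8aR)-5-(but-3-yn-1-yl)-2,2,4a,6-tetramethyl-6-(oxiran-2-yl)hexahydro-4H-1,3-benzodioxine
Product: 17 C3–O/C24–O acetonide of [(1R,4aS,5R,6R,8aR)-6-hydroxy-5-(hydroxymethyl)-5,8a-dimethyl-2-methylidenedecahydronaphthalen-1-yl]methanol (C11–OH free)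
Conditions: Cp2TiCl2 (10 mol %), Mn dust, 2,4,6-collidine·HCl, THF (5 mM in 16), rt
Reagents that add atoms: none
Why: Cp2TiCl (trivalent titanium, formed from Cp2TiCl2 and Mn dust) transfers one electron to the oxirane and cleaves the C9–O bond, giving the secondary C9 radical with the C11 oxygen on titanium; either oxirane epimer gives the same planar radical, and opening toward the more substituted carbon follows radical stability. The closest known reaction type is the titanocene‑mediated reductive epoxide opening with radical cyclisation onto an alkyne, run catalytically with collidinium chloride as proton source. Ring B closes by 6‑exo‑dig attack of C9 on C8 of the terminal alkyne, and the C12 vinyl radical takes a hydrogen atom from THF to leave the C8=C12 methylidene. The new stereocentre C9 is set in a chair‑like transition state that is trans‑fused to ring A with the C11H2O–Ti group equatorial, away from the axial C5–H and C7–H, so that C9–H ends up axial on the face opposite the C10 methyl. The step needs ring closure to outrun capture of the C9 radical by a second Cp2TiCl (which would deoxygenate to the vinyl compound) and hydrogen abstraction from the solvent. This is secured by the radical carbon and the butynyl chain sitting trans on adjacent ring A carbons next to the quaternary C10 (a pre‑organised closure) and by the low titanium concentration at high dilution.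

**Step 12**
Reactants: 17 C3–O/C24–O acetonide of the methylidene decalin triol; 18 umbelliferone
Product: 19 C3–O/C24–O acetonide of 7-{[(1R,4aS,5R,6R,8aR)-6-hydroxy-5-(hydroxymethyl)-5,8a-dimethyl-2-methylidenedecahydronaphthalen-1-yl]methoxy}-2H-chromen-2-one
Conditions: PPh3, DIAD, THF, 0 °C → rt
Reagents that add atoms: none
Why: Mitsunobu etherification: the acidic phenol protonates the betaine and its anion displaces the oxyphosphonium at the primary C11, so no stereocentre is touched.

**Step 13**
Reactants: 19 acetonide of the coumarin ether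
Product: 20 7-{[(1R,4aS,5R,6R,8aR)-6-hydroxy-5-(hydroxymethyl)-5,8a-dimethyl-2-methylidenedecahydronaphthalen-1-yl]methoxy}-2H-chromen-2-one (CNP0149624.1)
Conditions: AcOH/H2O (4:1), 40 °C
Reagents that add atoms: none
Why: Acetal hydrolysis in weak aqueous acid frees the C3 and C24 hydroxyls, while the exocyclic alkene, the aryl ether and the lactone are stable under these conditions.

**Compound list**
1 | methyl acetate | COC(C)=O | starting material
2 | acrolein | C=CC=O | starting material
3 | methyl 3-hydroxypent-4-enoate (racemic) | C=CC(O)CC(=O)OC | intermediate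
4 | methyl 3-oxopent-4-enoate | C=CC(=O)CC(=O)OC | intermediate
5 | methyl (2Z)-3-[(tert-butyldimethylsilyl)oxy]penta-2,4-dienoate | COC(=O)/C=C(\O[Si](C)(C)C(C)(C)C)C=C | intermediate
6 | pent-4-yn-1-ol | C#CCCCO | starting material
7 | 2-(triphenylphosphoranylidene)propanal | CC(C=O)=P(c1ccccc1)(c1ccccc1)c1ccccc1 | starting material
8 | pent-4-ynal | C#CCCC=O | intermediate (not isolated)
9 | (2E)-2-methylhept-2-en-6-ynal | C#CCC/C=C(\C)C=O | intermediate
10 | methyl (5R,6R)-6-(but-3-yn-1-yl)-2-[(tert-butyldimethylsilyl)oxy]-5-formyl-5-methylcyclohex-2-ene-1-carboxylate (C1 epimers) | C#CCC[C@@H]1C(C(=O)OC)C(O[Si](C)(C)C(C)(C)C)=CC[C@@]1(C)C=O | intermediate (not isolated)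
11 | methyl (2R,3R)-2-(but-3-yn-1-yl)-3-formyl-3-methyl-6-oxocyclohexane-1-carboxylate (C1 epimers plus enol) | C#CCC[C@@H]1C(C(=O)OC)C(=O)CC[C@@]1(C)C=O | intermediate
12 | methyl (1S,2S,3R)-2-(but-3-yn-1-yl)-3-formyl-1,3-dimethyl-6-oxocyclohexane-1-carboxylate | C#CCC[C@@H]1[C@](C)(C(=O)OC)C(=O)CC[C@@]1(C)C=O | intermediate
13 | (1R,2R,3S,4R)-3-(but-3-yn-1-yl)-2,4-bis(hydroxymethyl)-2,4-dimethylcyclohexan-1-ol | C#CCC[C@@H]1[C@](C)(CO)[C@H](O)CC[C@@]1(C)CO | intermediate
14 | [(4aR,5S,6R,8aR)-5-(but-3-yn-1-yl)-2,2,4a,6-tetramethylhexahydro-4H-1,3-benzodioxin-6-yl]methanol | C#CCC[C@@H]1[C@]2(C)COC(C)(C)O[C@@H]2CC[C@@]1(C)CO | intermediate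
15 | (4aR,5R,6R,8aR)-5-(but-3-yn-1-yl)-2,2,4a,6-tetramethylhexahydro-4H-1,3-benzodioxine-6-carbaldehyde | C#CCC[C@@H]1[C@]2(C)COC(C)(C)O[C@@H]2CC[C@@]1(C)C=O | intermediate
16 | (4aR,5S,6R,8aR)-5-(but-3-yn-1-yl)-2,2,4a,6-tetramethyl-6-(oxiran-2-yl)hexahydro-4H-1,3-benzodioxine, both oxirane epimers (ring A epoxy alkyne, key-step precursor) | C#CCC[C@@H]1[C@]2(C)COC(C)(C)O[C@@H]2CC[C@@]1(C)C3CO3 | intermediate
17 | C3–O/C24–O acetonide of [(1R,4aS,5R,6R,8aR)-6-hydroxy-5-(hydroxymethyl)-5,8a-dimethyl-2-methylidenedecahydronaphthalen-1-yl]methanol (key-step product) | C=C1CC[C@@H]2[C@]3(C)COC(C)(C)O[C@@H]3CC[C@@]2(C)[C@@H]1CO | intermediate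
18 | umbelliferone (7-hydroxy-2H-chromen-2-one) | O=c1ccc2ccc(O)cc2o1 | starting material
19 | C3–O/C24–O acetonide of 7-{[(1R,4aS,5R,6R,8aR)-6-hydroxy-5-(hydroxymethyl)-5,8a-dimethyl-2-methylidenedecahydronaphthalen-1-yl]methoxy}-2H-chromen-2-one | C=C1CC[C@@H]2[C@]3(C)COC(C)(C)O[C@@H]3CC[C@@]2(C)[C@@H]1COc1ccc2ccc(=O)oc2c1 | intermediate
20 | 7-{[(1R,4aS,5R,6R,8aR)-6-hydroxy-5-(hydroxymethyl)-5,8a-dimethyl-2-methylidenedecahydronaphthalen-1-yl]methoxy}-2H-chromen-2-one | C=C1CC[C@@H]2[C@](C)(CO)[C@H](O)CC[C@@]2(C)[C@@H]1COc1ccc2ccc(=O)oc2c1 | target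

**Step count**
Total: 13 steps. Longest linear sequence: 12 steps (steps 1–3 and 5–13).

**Steps most likely to fail**

Step 11. The C9 radical may be captured by a second Cp2TiCl and lose the titanoxy group by β‑elimination, or take a hydrogen atom from the solvent, before the 6‑exo‑dig closure. The fallback generates the same C9 radical in a tin hydride chain; it sets out from aldehyde 15 and returns at 17. [(4‑Methoxybenzyl)oxy]methyllithium (from tributyl{[(4‑methoxybenzyl)oxy]methyl}stannane and n‑BuLi, THF, −78 °C) should add to 15 to give the C9 carbinol C11 4‑methoxybenzyl ether F1 as both C9 epimers. O‑Phenyl chlorothionoformate with pyridine and DMAP should convert it into the C9 phenyl thionocarbonate F2. Bu3SnH and AIBN in toluene at 90 °C, added by syringe pump, should fragment the thionocarbonate (Barton–McCombie), and the C9 radical should close onto the alkyne to the methylidene decalin C11 4‑methoxybenzyl ether F3. DDQ in CH2Cl2 with pH 7 buffer should then free the C11 alcohol 17.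

Step 5. The ester‑bearing silyloxy diene may be too weak a partner for the trisubstituted enal, Mukaiyama‑type addition at the formyl group may compete, or facial discrimination by the catalyst may be poor. The fallback gives up catalyst control and resolves; it sets out from 5 and 9 and returns at 14. Cycloaddition promoted by Me2AlCl (CH2Cl2, −78 °C) with the same acid work‑up should give the racemic silyl enol ether (10 with ent‑10 F4) and from it 11 with ent‑11 F5. Steps 6 to 8 on the racemate should give 12 with ent‑12 F6, 13 with ent‑13 F7 and 14 with ent‑14 F8. Esterification with (S)‑2‑methoxy‑2‑phenylacetic acid (DCC, DMAP, CH2Cl2) should give the (S)‑O‑methylmandelate of 14 F9 and the (S)‑O‑methylmandelate of ent‑14 F10, to be separated by chromatography or crystallisation. LiOH in THF/H2O should cleave F9 back to 14.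

Step 12. Displacement of the oxyphosphonium at the β‑branched C11 may be too slow, so that the activated alcohol is lost to elimination toward C9 or to alkylation of the hydrazide. The fallback forms the O–aryl bond in place of the O–C11 bond; it sets out from 17 and returns at 19. Palladium‑catalysed C–O coupling of 17 with 7‑bromo‑2H‑chromen‑2‑one (Pd(OAc)2, t‑BuBrettPhos, Cs2CO3, toluene, 90 °C) should give 19 directly, with no SN2 step at C11 and no new intermediate.

**Further compounds**
F1 | step 11 | 2-[(4-methoxybenzyl)oxy]-1-[(4aR,5S,6R,8aR)-5-(but-3-yn-1-yl)-2,2,4a,6-tetramethylhexahydro-4H-1,3-benzodioxin-6-yl]ethan-1-ol (C9 epimers) | C#CCC[C@@H]1[C@]2(C)COC(C)(C)O[C@@H]2CC[C@@]1(C)C(O)COCc1ccc(OC)cc1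
F2 | step 11 | O-phenyl thionocarbonate of F1 | C#CCC[C@@H]1[C@]2(C)COC(C)(C)O[C@@H]2CC[C@@]1(C)C(OC(=S)Oc1ccccc1)COCc1ccc(OC)cc1
F3 | step 11 | C11 4-methoxybenzyl ether of 17 | C=C1CC[C@@H]2[C@]3(C)COC(C)(C)O[C@@H]3CC[C@@]2(C)[C@@H]1COCc1ccc(OC)cc1
F4 | step 5 | ent-10 (not isolated) | C#CCC[C@H]1C(C(=O)OC)C(O[Si](C)(C)C(C)(C)C)=CC[C@]1(C)C=O
F5 | step 5 | ent-11 | C#CCC[C@H]1C(C(=O)OC)C(=O)CC[C@]1(C)C=O
F6 | step 5 | ent-12 | C#CCC[C@H]1[C@@](C)(C(=O)OC)C(=O)CC[C@]1(C)C=O
F7 | step 5 | ent-13 | C#CCC[C@H]1[C@@](C)(CO)[C@@H](O)CC[C@]1(C)CO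
F8 | step 5 | ent-14 | C#CCC[C@H]1[C@@]2(C)COC(C)(C)O[C@H]2CC[C@]1(C)CO
F9 | step 5 | (S)-O-methylmandelate of 14 | C#CCC[C@@H]1[C@]2(C)COC(C)(C)O[C@@H]2CC[C@@]1(C)COC(=O)[C@@H](OC)c1ccccc1
F10 | step 5 | (S)-O-methylmandelate of ent-14 | C#CCC[C@H]1[C@@]2(C)COC(C)(C)O[C@H]2CC[C@]1(C)COC(=O)[C@@H](OC)c1ccccc1
F0 | step 12 | none | none
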